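Both carboxyl carbons are cut away from the backbone: C1 from C2 and C4 from C3. These carbons sit on the neighbouring stereocentres C2 (carrying ring A) and C3 (carrying the CH2–ring B group) on the same face, so one palladium-catalysed oxidative bis(methoxycarbonylation) of a (Z)-C2=C3 alkene, consuming two CO and two methanol, should forge the C1–C2 and C3–C4 bonds and both stereocentres in a single syn addition; no ring forms. The precursor is the (Z)-1-(ring A)-3-(ring B)propene with both phenols masked as triisopropylsilyl ethers, assembled by Sonogashira coupling and semi-hydrogenation. Desilylation and a protease that distinguishes the C4 ester from the C1 ester finish the route.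

Key step: step 9

Remarks on the chemistry: C1 is the ester carbon on C2 (the carbon bearing ring A); C4 is the acid carbon on C3 (the carbon bearing the ring B benzyl group). Syn addition to the (Z)-alkene can give only the (2S,3S)/(2R,3R) pair. The enantiomer of the bis(oxazoline) is chosen so that it selects the face leading to (2S,3S); both enantiomers are commercial, and the sense is to be established in a pilot run.

Step 1
Reactants: 1 4-hydroxybenzaldehyde; 2 prenyl bromide (1-bromo-3-methylbut-2-ene)
Product: 3 4-hydroxy-3-(3-methylbut-2-en-1-yl)benzaldehyde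
Conditions: KOH (1.1 equiv), H2O, rt; then 1 M HCl to pH 5
Reagents that add atoms: none
Why: Ortho C-alkylation of a phenoxide (SN2 at the primary allylic bromide): in water the solvated oxygen is a poor nucleophile and the para position is blocked by the formyl group, so attack through the ring carbon next to oxygen should give the unrearranged prenyl phenol, separable from the O-prenyl ether by chromatography.

Step 2
Reactants: 3 4-hydroxy-3-(3-methylbut-2-en-1-yl)benzaldehyde
Product: 4 3-(3-methylbut-2-en-1-yl)-4-(triisopropylsilyloxy)benzaldehyde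
Conditions: iPr3SiCl, imidazole, DMF, rt
Reagents that add atoms: triisopropylsilyl chloride, CC(C)[Si](Cl)(C(C)C)C(C)C
Why: Imidazole-promoted silyl ether formation masks the phenol for the Grignard and palladium steps; the triisopropylsilyl group is chosen because its aryl ethers should survive the basic steps and the acidic methanol of the dicarbonylation, so that the ortho-prenyl phenol is never exposed to divalent palladium.

Step 3
Reactants: 4 3-(3-methylbut-2-en-1-yl)-4-(triisopropylsilyloxy)benzaldehyde
Product: 5 [3-(3-methylbut-2-en-1-yl)-4-(triisopropylsilyloxy)phenyl]methanol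
Conditions: NaBH4, EtOH/THF, 0 °C
Reagents that add atoms: none
Why: NaBH4 reduction of the aldehyde to the benzylic alcohol is chemoselective and should leave the prenyl alkene and the aryl silyl ether untouched at 0 °C.

Step 4
Reactants: 5 [3-(3-methylbut-2-en-1-yl)-4-(triisopropylsilyloxy)phenyl]methanol
Product: 6 [4-(bromomethyl)-2-(3-methylbut-2-en-1-yl)phenoxy]triisopropylsilane
Conditions: CBr4, PPh3, CH2Cl2, 0 °C
Reagents that add atoms: carbon tetrabromide, BrC(Br)(Br)Br
Why: Appel bromination proceeds under neutral conditions through an alkoxyphosphonium ion, so the acid-sensitive prenyl group and the silyl ether should survive; the benzylic bromide is used without long storage.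

Step 5
Reactants: 6 [4-(bromomethyl)-2-(3-methylbut-2-en-1-yl)phenoxy]triisopropylsilane; 7 ethynylmagnesium bromide
Product: 8 triisopropyl[2-(3-methylbut-2-en-1-yl)-4-(prop-2-yn-1-yl)phenoxy]silane
Conditions: 7 (3 equiv, 0.5 M in THF), CuBr·SMe2 (10 mol%), THF, 0 to 45 °C
Reagents that add atoms: none
Why: Copper-catalysed coupling of an alkynyl Grignard reagent with a benzylic bromide (sp–sp3 substitution) installs the propargyl unit, the excess of Grignard reagent suppressing a second benzylation of the product alkyne.

Step 6
Reactants: 9 4-iodophenol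
Product: 10 (4-iodophenoxy)triisopropylsilane
Conditions: iPr3SiCl, imidazole, DMF, rt
Reagents that add atoms: triisopropylsilyl chloride, CC(C)[Si](Cl)(C(C)C)C(C)C
Why: Imidazole-promoted silylation of the phenol gives the ring A coupling partner with the same protecting group as ring B, so that one fluoride treatment later frees both phenols.

Step 7
Reactants: 8 triisopropyl[2-(3-methylbut-2-en-1-yl)-4-(prop-2-yn-1-yl)phenoxy]silane; 10 (4-iodophenoxy)triisopropylsilane
Product: 11 1-[4-(triisopropylsilyloxy)phenyl]-3-[3-(3-methylbut-2-en-1-yl)-4-(triisopropylsilyloxy)phenyl]prop-1-yne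
Conditions: PdCl2(PPh3)2 (2 mol%), CuI (4 mol%), Et3N/THF 1:1, rt, degassed
Reagents that add atoms: none
Why: Sonogashira coupling of the terminal alkyne with the aryl iodide runs at room temperature, where the mild amine base should not isomerise the doubly activated propargylic CH2 to an allene.

Step 8
Reactants: 11 1-[4-(triisopropylsilyloxy)phenyl]-3-[3-(3-methylbut-2-en-1-yl)-4-(triisopropylsilyloxy)phenyl]prop-1-yne
Product: 12 (Z)-1-[4-(triisopropylsilyloxy)phenyl]-3-[3-(3-methylbut-2-en-1-yl)-4-(triisopropylsilyloxy)phenyl]prop-1-ene
Conditions: H2 (1 atm), Pd/CaCO3 poisoned with Pb(OAc)2, quinoline, EtOAc, rt, stopped after 1 equiv H2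
Reagents that add atoms: none
Why: Lindlar-type semi-hydrogenation delivers both hydrogens syn from the lead-poisoned palladium surface and so gives the (Z)-alkene; the trisubstituted prenyl alkene is not reduced on this catalyst, and quinoline with a stop after one equivalent of H2 should prevent over-reduction and double-bond migration.

Step 9
Reactants: 12 (Z)-1-[4-(triisopropylsilyloxy)phenyl]-3-[3-(3-methylbut-2-en-1-yl)-4-(triisopropylsilyloxy)phenyl]prop-1-ene; 13 carbon monoxide; 14 methanol
Product: 15 dimethyl (2S,3S)-2-[4-(triisopropylsilyloxy)phenyl]-3-{[3-(3-methylbut-2-en-1-yl)-4-(triisopropylsilyloxy)phenyl]methyl}butanedioate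
Conditions: CO (5 bar), Pd(OCOCF3)2 (5 mol%), 2,2'-isopropylidenebis(4-phenyl-2-oxazoline) (6 mol%, the enantiomer that delivers the (2S,3S)-diester), p-benzoquinone (1.5 equiv), MeOH/THF 1:1, 20 °C
Reagents that add atoms: carbon monoxide, [C-]#[O+] (second molecule, in addition to 13); methanol, CO (second molecule, in addition to 14)
Why: Oxidative bis(methoxycarbonylation): methanol attacks CO on the divalent palladium–bis(oxazoline) complex to give a methoxycarbonyl–palladium species, which adds syn across the C2=C3 alkene with palladium at the benzylic C2 and CO2Me at C3, a second CO then inserts into the Pd–C2 bond with retention, a second methanol cleaves the acyl–palladium to release 15, and p-benzoquinone returns zerovalent palladium to the divalent state, so that two molecules each of CO and methanol end up in the product. The closest known reactions are the asymmetric bis(alkoxycarbonylation) of vinylarenes with palladium and chiral nitrogen ligands and the stereospecific syn-dicarbonylation of cis-1,2-disubstituted aryl alkenes with Pd(OCOCF3)2, diimine ligands and p-benzoquinone. No ring is closed. C2 and C3 are set together: their relative configuration follows from syn addition to the (Z)-alkene, and the absolute sense from the alkene face bound by the twofold-symmetric chiral ligand. The step needs site selectivity for the disubstituted styrene-type alkene over the prenyl group, which the steric bulk of the trisubstituted alkene should secure, and carbonylation must outrun β-hydride elimination and allylic C–H palladation at the doubly activated CH2, which CO pressure, low temperature and p-benzoquinone as hydride scavenger should favour. The regiochemistry of the first insertion is immaterial, since both carbons receive the same CO2Me group.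

Step 10
Reactants: 15 dimethyl (2S,3S)-2-[4-(triisopropylsilyloxy)phenyl]-3-{[3-(3-methylbut-2-en-1-yl)-4-(triisopropylsilyloxy)phenyl]methyl}butanedioate
Product: 16 dimethyl (2S,3S)-2-(4-hydroxyphenyl)-3-{[4-hydroxy-3-(3-methylbut-2-en-1-yl)phenyl]methyl}butanedioate
Conditions: Bu4NF/AcOH 1:1 (2.5 equiv), THF, 0 °C
Reagents that add atoms: none
Why: Fluoride cleavage of aryl silyl ethers, buffered with acetic acid so that the liberated phenoxides are protonated at once, should free both phenols without epimerising the benzylic C2 centre or touching the methyl esters and the prenyl group.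

Step 11
Reactants: 16 dimethyl (2S,3S)-2-(4-hydroxyphenyl)-3-{[4-hydroxy-3-(3-methylbut-2-en-1-yl)phenyl]methyl}butanedioate
Product: 17 Asperteretal G2, (2S,3S)-3-(4-hydroxyphenyl)-2-{[4-hydroxy-3-(3-methylbut-2-en-1-yl)phenyl]methyl}-4-methoxy-4-oxobutanoic acid
Conditions: α-chymotrypsin, 0.1 M NaH2PO4/Na2HPO4 buffer pH 7.5/DMSO 9:1, 30 °C; then citric acid to pH 3, EtOAc
Reagents that add atoms: water, O
Why: Protease-catalysed regioselective ester hydrolysis: seen from C4, C3 is the α-carbon of a tyrosine-like acyl unit whose side chain (C2 carrying ring A) can fill the aromatic S1 pocket while the ring B benzyl group takes the place of the acylamino group, an arrangement of the natural L sense, whereas C1 sits directly on the aryl-bearing carbon (arylglycine-like) and has no comparable productive binding mode, and the neutral pH should leave the C2 centre intact.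

Compound list
1 | 4-hydroxybenzaldehyde | O=Cc1ccc(O)cc1 | starting material
2 | prenyl bromide (1-bromo-3-methylbut-2-ene) | CC(C)=CCBr | starting material
3 | 4-hydroxy-3-(3-methylbut-2-en-1-yl)benzaldehyde | CC(C)=CCc1cc(C=O)ccc1O | intermediate
4 | 3-(3-methylbut-2-en-1-yl)-4-(triisopropylsilyloxy)benzaldehyde | CC(C)=CCc1cc(C=O)ccc1O[Si](C(C)C)(C(C)C)C(C)C | intermediate
5 | [3-(3-methylbut-2-en-1-yl)-4-(triisopropylsilyloxy)phenyl]methanol | CC(C)=CCc1cc(CO)ccc1O[Si](C(C)C)(C(C)C)C(C)C | intermediate
6 | [4-(bromomethyl)-2-(3-methylbut-2-en-1-yl)phenoxy]triisopropylsilane | CC(C)=CCc1cc(CBr)ccc1O[Si](C(C)C)(C(C)C)C(C)C | intermediate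
7 | ethynylmagnesium bromide | C#C[Mg]Br | starting material
8 | triisopropyl[2-(3-methylbut-2-en-1-yl)-4-(prop-2-yn-1-yl)phenoxy]silane | C#CCc1ccc(O[Si](C(C)C)(C(C)C)C(C)C)c(CC=C(C)C)c1 | intermediate
9 | 4-iodophenol | Oc1ccc(I)cc1 | starting material
10 | (4-iodophenoxy)triisopropylsilane | CC(C)[Si](Oc1ccc(I)cc1)(C(C)C)C(C)C | intermediate
11 | 1-[4-(triisopropylsilyloxy)phenyl]-3-[3-(3-methylbut-2-en-1-yl)-4-(triisopropylsilyloxy)phenyl]prop-1-yne | CC(C)[Si](Oc1ccc(C#CCc2ccc(O[Si](C(C)C)(C(C)C)C(C)C)c(CC=C(C)C)c2)cc1)(C(C)C)C(C)C | intermediate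
12 | (Z)-1-[4-(triisopropylsilyloxy)phenyl]-3-[3-(3-methylbut-2-en-1-yl)-4-(triisopropylsilyloxy)phenyl]prop-1-ene | CC(C)[Si](Oc1ccc(/C=C\Cc2ccc(O[Si](C(C)C)(C(C)C)C(C)C)c(CC=C(C)C)c2)cc1)(C(C)C)C(C)C | intermediate
13 | carbon monoxide | [C-]#[O+] | starting material
14 | methanol | CO | starting material
15 | dimethyl (2S,3S)-2-[4-(triisopropylsilyloxy)phenyl]-3-{[3-(3-methylbut-2-en-1-yl)-4-(triisopropylsilyloxy)phenyl]methyl}butanedioate | COC(=O)[C@H](c1ccc(O[Si](C(C)C)(C(C)C)C(C)C)cc1)[C@H](Cc1ccc(O[Si](C(C)C)(C(C)C)C(C)C)c(CC=C(C)C)c1)C(=O)OC | intermediate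
16 | dimethyl (2S,3S)-2-(4-hydroxyphenyl)-3-{[4-hydroxy-3-(3-methylbut-2-en-1-yl)phenyl]methyl}butanedioate | COC(=O)[C@H](c1ccc(O)cc1)[C@H](Cc1ccc(O)c(CC=C(C)C)c1)C(=O)OC | intermediate
17 | Asperteretal G2, (2S,3S)-3-(4-hydroxyphenyl)-2-{[4-hydroxy-3-(3-methylbut-2-en-1-yl)phenyl]methyl}-4-methoxy-4-oxobutanoic acid | COC(=O)[C@H](c1ccc(O)cc1)[C@H](Cc1ccc(O)c(CC=C(C)C)c1)C(=O)O | target

Total step count: 11. Longest linear sequence: 10 steps (steps 1–5, then 7–11).

Steps most likely to fail

Step 9. The likeliest failure is weak facial discrimination by the chiral ligand on an internal (Z)-alkene, leaving 15 with low enantiomeric purity. The fallback sets out from 12 and runs the same syn-dicarbonylation without a chiral ligand: Pd(OCOCF3)2 with N,N'-bis(2,6-dimethylphenyl)butane-2,3-diimine, p-benzoquinone, a little p-TsOH and CO in MeOH/THF at 20 °C, a combination known to add stereospecifically syn to cis-1,2-disubstituted alkenes. This should give 15 as a racemate with its enantiomer, dimethyl (2R,3R)-2-[4-(triisopropylsilyloxy)phenyl]-3-{[3-(3-methylbut-2-en-1-yl)-4-(triisopropylsilyloxy)phenyl]methyl}butanedioate F1. The enantiomers are separated by preparative HPLC on a cellulose tris(3,5-dimethylphenylcarbamate) stationary phase, and the route is rejoined at 15.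

Step 11. The enzyme may fail to turn over the hindered, doubly branched diester, since the extra ester group on C2 and the prenyl group may obstruct binding, or it may hydrolyse at C1 as well. The fallback sets out from 15, before desilylation, and uses partial hydrolysis with Me3SnOH in 1,2-dichloroethane at 70 °C, a reagent that cleaves methyl esters without epimerising adjacent centres. It should give a mixture of the C4 acid, (2S,3S)-4-methoxy-4-oxo-3-[4-(triisopropylsilyloxy)phenyl]-2-{[3-(3-methylbut-2-en-1-yl)-4-(triisopropylsilyloxy)phenyl]methyl}butanoic acid F2, and the C1 acid, (2S,3S)-4-methoxy-4-oxo-2-[4-(triisopropylsilyloxy)phenyl]-3-{[3-(3-methylbut-2-en-1-yl)-4-(triisopropylsilyloxy)phenyl]methyl}butanoic acid F3. The two are separated on silica; intrinsic selectivity may well favour F3, so recycling is part of the plan. F3 is re-methylated to 15 with trimethylsilyldiazomethane in toluene/MeOH and recycled together with recovered 15. F2 is desilylated with Bu4NF/AcOH in THF at 0 °C, as in step 10, which gives 17 directly.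

Step 1. O-alkylation and double alkylation of the ambident phenoxide may outrun the wanted ortho C-alkylation. The fallback sets out from 1, which is brominated ortho to the hydroxyl group (Br2, AcOH, rt) to 3-bromo-4-hydroxybenzaldehyde F4. The prenyl group is then introduced at the carbon that carried bromine by Stille coupling with tributyl(3-methylbut-2-en-1-yl)stannane (Pd(PPh3)4, DMF, 100 °C), which should give the linear prenyl arene 3, where the route is rejoined.

Further compounds
F1 | step 9 | dimethyl (2R,3R)-2-[4-(triisopropylsilyloxy)phenyl]-3-{[3-(3-methylbut-2-en-1-yl)-4-(triisopropylsilyloxy)phenyl]methyl}butanedioate | COC(=O)[C@@H](c1ccc(O[Si](C(C)C)(C(C)C)C(C)C)cc1)[C@@H](Cc1ccc(O[Si](C(C)C)(C(C)C)C(C)C)c(CC=C(C)C)c1)C(=O)OC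
F2 | step 11 | (2S,3S)-4-methoxy-4-oxo-3-[4-(triisopropylsilyloxy)phenyl]-2-{[3-(3-methylbut-2-en-1-yl)-4-(triisopropylsilyloxy)phenyl]methyl}butanoic acid | COC(=O)[C@H](c1ccc(O[Si](C(C)C)(C(C)C)C(C)C)cc1)[C@H](Cc1ccc(O[Si](C(C)C)(C(C)C)C(C)C)c(CC=C(C)C)c1)C(=O)O
F3 | step 11 | (2S,3S)-4-methoxy-4-oxo-2-[4-(triisopropylsilyloxy)phenyl]-3-{[3-(3-methylbut-2-en-1-yl)-4-(triisopropylsilyloxy)phenyl]methyl}butanoic acid | OC(=O)[C@H](c1ccc(O[Si](C(C)C)(C(C)C)C(C)C)cc1)[C@H](Cc1ccc(O[Si](C(C)C)(C(C)C)C(C)C)c(CC=C(C)C)c1)C(=O)OC
F4 | step 1 | 3-bromo-4-hydroxybenzaldehyde | O=Cc1ccc(O)c(Br)c1
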